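**Plan**

1. Retrosynthesis: the three ester C–O bonds are cut first (aryl angelate, benzylic (R)-2-methylbutanoate, primary acetate). The oxirane is then opened at its CH2–O bond to a bromohydrin held as a cyclic carbonate, the tertiary benzylic C–O and the C–Br bond are cut together to a 2-arylallyl tert-butyl carbonate, and last the aryl–alkenyl C–C bond.
2. Enabling feature: the oxirane oxygen on the fully substituted benzylic carbon lies 1,2 to the oxygen of the acetoxymethyl arm. That primary oxygen, worn as a tert-butyl carbonate, can hand its carbonyl oxygen to the benzylic carbon through a five-membered 1,3-dioxolan-2-one.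
3. Forward: silylation, Miyaura borylation and Suzuki coupling attach the 3-hydroxyprop-1-en-2-yl unit to the arene. Carbonate formation and bromocyclisation close the dioxolanone, and methanolysis exchanges it for the oxirane. Acetylation, aldehyde reduction, esterification and desilylative angeloylation complete the three esters.
4. Stereochemistry: the quaternary oxirane carbon is fixed in the bromocyclisation by hydroquinidine or hydroquinine 1,4-phthalazinediyl diether, (DHQD)2PHAL or (DHQ)2PHAL, and none of its bonds is broken afterwards. The second stereocentre and the (Z)-alkene are bought in with (R)-2-methylbutanoic acid and angelic anhydride.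
5. The benzylic carbon is carried as an aldehyde until the carbonate has been methanolysed, so no carboxylic ester is exposed to the palladium steps or to K2CO3/MeOH.

Key step: step 5

Assumption: one of the pseudoenantiomers (DHQD)2PHAL and (DHQ)2PHAL is taken to deliver bromine to the alkene face that leads to the (S)-dioxolanone 12; the sense of induction is to be established on the first run.

**Route**

Step 1
Reactants: 1 3-hydroxy-4-iodobenzaldehyde; 2 chlorotri(propan-2-yl)silane (TIPSCl)
Product: 3 4-iodo-3-[tri(propan-2-yl)silyloxy]benzaldehyde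
Conditions: TIPSCl, imidazole, DMF, rt
Reagents that add atoms: chlorotri(propan-2-yl)silane, CC(C)[Si](Cl)(C(C)C)C(C)C
Why: Imidazole-promoted O-silylation of the phenol (silyl ether formation) is reliable even next to iodine, and the bulky triisopropylsilyl ether is chosen because it should withstand the carbonate and phosphate bases used later while leaving under fluoride.

Step 2
Reactants: 3 4-iodo-3-[tri(propan-2-yl)silyloxy]benzaldehyde; 4 bis(pinacolato)diboron
Product: 5 4-(4,4,5,5-tetramethyl-1,3,2-dioxaborolan-2-yl)-3-[tri(propan-2-yl)silyloxy]benzaldehyde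
Conditions: B2pin2, PdCl2(dppf) (dppf = 1,1'-bis(diphenylphosphino)ferrocene, 5 mol %), KOAc, 1,4-dioxane, 85 °C
Reagents that add atoms: bis(pinacolato)diboron, CC1(C)OB(OC1(C)C)B1OC(C)(C)C(C)(C)O1
Why: Miyaura borylation, in which zerovalent palladium inserts into the aryl C–I bond and acetate-assisted transmetalation from B2pin2 gives the pinacol boronate under conditions that aldehydes and aryl silyl ethers tolerate.

Step 3
Reactants: 5 4-(4,4,5,5-tetramethyl-1,3,2-dioxaborolan-2-yl)-3-[tri(propan-2-yl)silyloxy]benzaldehyde; 6 2-bromoprop-2-en-1-ol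
Product: 7 4-(3-hydroxyprop-1-en-2-yl)-3-[tri(propan-2-yl)silyloxy]benzaldehyde
Conditions: Pd(OAc)2 (5 mol %), 2-dicyclohexylphosphino-2',6'-dimethoxybiphenyl (SPhos, 10 mol %), K3PO4, THF–H2O (10:1), 50 °C
Reagents that add atoms: 2-bromoprop-2-en-1-ol, OCC(Br)=C
Why: Suzuki–Miyaura coupling of the aryl boronate with the vinyl bromide, for which the bulky electron-rich SPhos ligand suits the ortho-substituted boronate and the free allylic hydroxyl needs no protection.

Step 4
Reactants: 7 4-(3-hydroxyprop-1-en-2-yl)-3-[tri(propan-2-yl)silyloxy]benzaldehyde; 8 di-tert-butyl dicarbonate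
Product: 9 tert-butyl 2-{4-formyl-2-[tri(propan-2-yl)silyloxy]phenyl}prop-2-en-1-yl carbonate
Conditions: Boc2O, 4-(dimethylamino)pyridine (DMAP, 10 mol %), MeCN, 0 °C to rt
Reagents that add atoms: di-tert-butyl dicarbonate, CC(C)(C)OC(=O)OC(=O)OC(C)(C)C
Why: DMAP-catalysed O-acylation of the primary allylic alcohol by Boc2O (tert-butyl carbonate formation) runs under neutral conditions that leave the aldehyde and the silyl ether alone.

Step 5
Reactants: 9 tert-butyl 2-{4-formyl-2-[tri(propan-2-yl)silyloxy]phenyl}prop-2-en-1-yl carbonate; 10 N-bromosuccinimide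
Product: 12 (4S)-4-(bromomethyl)-4-{4-formyl-2-[tri(propan-2-yl)silyloxy]phenyl}-1,3-dioxolan-2-one, via 2-tert-butoxy-1,3-dioxolan-2-ylium ion 11 (not isolated)
Conditions: N-bromosuccinimide (1.2 equiv), hydroquinidine or hydroquinine 1,4-phthalazinediyl diether, (DHQD)2PHAL or (DHQ)2PHAL (10 mol %, the pseudoenantiomer that gives (S)-12), toluene–CHCl3 (2:1), −40 °C, dark
Reagents that add atoms: N-bromosuccinimide, O=C1CCC(=O)N1Br
Why: Proposed new method: the quinuclidine nitrogen of the alkaloid dimer activates NBS and passes bromine to one face of the 1,1-disubstituted styrene, the carbonyl oxygen of the carbonate opens the bromonium ion anti at the benzylic carbon to give the 2-tert-butoxy-1,3-dioxolan-2-ylium ion 11, and loss of isobutene (the proton going to the succinimide anion) leaves the neutral cyclic carbonate 12 with the new tertiary C–O and C–Br bonds. The closest known reaction types are the cinchona-alkaloid-catalysed enantioselective halocyclisations of 1,1-disubstituted alkenes bearing amide, carbamate or carboxylic acid nucleophiles and the racemic halocyclisation of allylic and homoallylic tert-butyl carbonates; only the pairing of the carbonate nucleophile with alkaloid control is untested. The dioxolanone ring closes in the 5-exo mode, the bromomethyl carbon remaining outside the ring. The single new stereocentre, quaternary C4, is controlled by the catalyst, which chooses the alkene face that receives bromine and thereby the opposite face for oxygen. The step needs enantiofacial selectivity, Markovnikov 5-exo regioselectivity and preference for the alkene over the arene: the tether length and the tertiary aryl-substituted carbon secure the regiochemistry, and the formyl group deactivates the silyloxyarene towards ring bromination.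

Step 6
Reactants: 12 (4S)-4-(bromomethyl)-4-{4-formyl-2-[tri(propan-2-yl)silyloxy]phenyl}-1,3-dioxolan-2-one
Product: 14 4-[(2S)-2-(hydroxymethyl)oxiran-2-yl]-3-[tri(propan-2-yl)silyloxy]benzaldehyde, via bromodiol 13 (not isolated)
Conditions: K2CO3 (2 equiv), MeOH, 0 °C
Reagents that add atoms: none
Why: Carbonate methanolysis followed by Williamson-type epoxide closure, in which methoxide transesterifies the strained cyclic carbonate to dimethyl carbonate and the tertiary alkoxide of bromodiol 13 displaces the neighbouring primary bromide (3-exo-tet), so the quaternary stereocentre is carried over unchanged because none of its bonds is broken.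

Step 7
Reactants: 14 4-[(2S)-2-(hydroxymethyl)oxiran-2-yl]-3-[tri(propan-2-yl)silyloxy]benzaldehyde; 15 acetic anhydride
Product: 16 [(2R)-2-{4-formyl-2-[tri(propan-2-yl)silyloxy]phenyl}oxiran-2-yl]methyl acetate
Conditions: Ac2O, pyridine, DMAP (5 mol %), CH2Cl2, 0 °C
Reagents that add atoms: acetic anhydride, CC(=O)OC(C)=O
Why: Base-mediated acetylation of the primary alcohol keeps the medium non-acidic, which the aryl-substituted oxirane requires (the descriptor changes from S to R only because the acetoxymethyl arm now outranks the ring CH2).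

Step 8
Reactants: 16 [(2R)-2-{4-formyl-2-[tri(propan-2-yl)silyloxy]phenyl}oxiran-2-yl]methyl acetate
Product: 17 [(2R)-2-{4-(hydroxymethyl)-2-[tri(propan-2-yl)silyloxy]phenyl}oxiran-2-yl]methyl acetate
Conditions: NaBH4, THF–EtOH (4:1), −20 °C; pH 7 phosphate buffer
Reagents that add atoms: none
Why: Chemoselective sodium borohydride reduction of the aromatic aldehyde at low temperature should be much faster than any attack on the acetate, the oxirane or the silyl ether.

Step 9
Reactants: 17 [(2R)-2-{4-(hydroxymethyl)-2-[tri(propan-2-yl)silyloxy]phenyl}oxiran-2-yl]methyl acetate; 18 (2R)-2-methylbutanoic acid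
Product: 19 {4-[(2R)-2-(acetoxymethyl)oxiran-2-yl]-3-[tri(propan-2-yl)silyloxy]phenyl}methyl (2R)-2-methylbutanoate
Conditions: (R)-2-methylbutanoic acid, N,N'-dicyclohexylcarbodiimide (DCC), DMAP (10 mol %), CH2Cl2, 0 °C to rt
Reagents that add atoms: (2R)-2-methylbutanoic acid, OC(=O)[C@H](C)CC
Why: Steglich esterification of the benzylic alcohol, in which the acid is consumed as its O-acylisourea so the oxirane never meets a strong acid and the α-stereocentre of the saturated acid should not epimerise at 0 °C.

Step 10
Reactants: 19 {4-[(2R)-2-(acetoxymethyl)oxiran-2-yl]-3-[tri(propan-2-yl)silyloxy]phenyl}methyl (2R)-2-methylbutanoate; 20 angelic anhydride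
Product: 22 {4-[(2R)-2-(acetoxymethyl)oxiran-2-yl]-3-{[(2Z)-2-methylbut-2-enoyl]oxy}phenyl}methyl (2R)-2-methylbutanoate (CNP0256757.1), via tetrabutylammonium phenoxide 21 (not isolated)
Conditions: angelic anhydride (3 equiv), Bu4NF (1.1 equiv, added last), THF, −20 to 0 °C
Reagents that add atoms: angelic anhydride, C/C=C(/C)C(=O)OC(=O)/C(C)=C\C
Why: Fluoride-triggered desilylative acylation, in which fluoride cleaves the aryl O–Si bond and phenoxide 21 is captured at once by the excess anhydride, faster than the geometrically disfavoured 5-endo attack on the oxirane CH2, while the low temperature should preserve the (Z) geometry of the angelate.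

**Compound list**

1 | 3-hydroxy-4-iodobenzaldehyde | O=Cc1ccc(I)c(O)c1 | starting material
2 | chlorotri(propan-2-yl)silane (TIPSCl) | CC(C)[Si](Cl)(C(C)C)C(C)C | starting material
3 | 4-iodo-3-[tri(propan-2-yl)silyloxy]benzaldehyde | CC(C)[Si](C(C)C)(C(C)C)Oc1cc(C=O)ccc1I | intermediate
4 | bis(pinacolato)diboron | CC1(C)OB(OC1(C)C)B1OC(C)(C)C(C)(C)O1 | starting material
5 | 4-(4,4,5,5-tetramethyl-1,3,2-dioxaborolan-2-yl)-3-[tri(propan-2-yl)silyloxy]benzaldehyde | CC(C)[Si](C(C)C)(C(C)C)Oc1cc(C=O)ccc1B1OC(C)(C)C(C)(C)O1 | intermediate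
6 | 2-bromoprop-2-en-1-ol | OCC(Br)=C | starting material
7 | 4-(3-hydroxyprop-1-en-2-yl)-3-[tri(propan-2-yl)silyloxy]benzaldehyde | CC(C)[Si](C(C)C)(C(C)C)Oc1cc(C=O)ccc1C(=C)CO | intermediate
8 | di-tert-butyl dicarbonate | CC(C)(C)OC(=O)OC(=O)OC(C)(C)C | starting material
9 | tert-butyl 2-{4-formyl-2-[tri(propan-2-yl)silyloxy]phenyl}prop-2-en-1-yl carbonate | CC(C)[Si](C(C)C)(C(C)C)Oc1cc(C=O)ccc1C(=C)COC(=O)OC(C)(C)C | intermediate
10 | N-bromosuccinimide | O=C1CCC(=O)N1Br | starting material
11 | (4S)-4-(bromomethyl)-2-tert-butoxy-4-{4-formyl-2-[tri(propan-2-yl)silyloxy]phenyl}-1,3-dioxolan-2-ylium succinimidate (ion pair, not isolated) | CC(C)[Si](C(C)C)(C(C)C)Oc1cc(C=O)ccc1[C@@]1(CBr)CO[C+](OC(C)(C)C)O1.O=C1CCC(=O)[N-]1 | intermediate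
12 | (4S)-4-(bromomethyl)-4-{4-formyl-2-[tri(propan-2-yl)silyloxy]phenyl}-1,3-dioxolan-2-one | CC(C)[Si](C(C)C)(C(C)C)Oc1cc(C=O)ccc1[C@@]1(CBr)COC(=O)O1 | intermediate
13 | 4-[(2S)-1-bromo-2,3-dihydroxypropan-2-yl]-3-[tri(propan-2-yl)silyloxy]benzaldehyde (not isolated) | CC(C)[Si](C(C)C)(C(C)C)Oc1cc(C=O)ccc1[C@@](O)(CBr)CO | intermediate
14 | 4-[(2S)-2-(hydroxymethyl)oxiran-2-yl]-3-[tri(propan-2-yl)silyloxy]benzaldehyde | CC(C)[Si](C(C)C)(C(C)C)Oc1cc(C=O)ccc1[C@]1(CO)CO1 | intermediate
15 | acetic anhydride | CC(=O)OC(C)=O | starting material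
16 | [(2R)-2-{4-formyl-2-[tri(propan-2-yl)silyloxy]phenyl}oxiran-2-yl]methyl acetate | CC(C)[Si](C(C)C)(C(C)C)Oc1cc(C=O)ccc1[C@]1(COC(C)=O)CO1 | intermediate
17 | [(2R)-2-{4-(hydroxymethyl)-2-[tri(propan-2-yl)silyloxy]phenyl}oxiran-2-yl]methyl acetate | CC(C)[Si](C(C)C)(C(C)C)Oc1cc(CO)ccc1[C@]1(COC(C)=O)CO1 | intermediate
18 | (2R)-2-methylbutanoic acid | OC(=O)[C@H](C)CC | starting material
19 | {4-[(2R)-2-(acetoxymethyl)oxiran-2-yl]-3-[tri(propan-2-yl)silyloxy]phenyl}methyl (2R)-2-methylbutanoate | CC(C)[Si](C(C)C)(C(C)C)Oc1cc(COC(=O)[C@H](C)CC)ccc1[C@]1(COC(C)=O)CO1 | intermediate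
20 | angelic anhydride, (Z)-2-methylbut-2-enoic anhydride | C/C=C(/C)C(=O)OC(=O)/C(C)=C\C | starting material
21 | tetrabutylammonium 2-[(2R)-2-(acetoxymethyl)oxiran-2-yl]-5-{[(2R)-2-methylbutanoyl]oxymethyl}phenolate (not isolated) | CCCC[N+](CCCC)(CCCC)CCCC.[O-]c1cc(COC(=O)[C@H](C)CC)ccc1[C@]1(COC(C)=O)CO1 | intermediate
22 | {4-[(2R)-2-(acetoxymethyl)oxiran-2-yl]-3-{[(2Z)-2-methylbut-2-enoyl]oxy}phenyl}methyl (2R)-2-methylbutanoate (CNP0256757.1) | C/C=C(/C)C(=O)Oc1cc(COC(=O)[C@H](C)CC)ccc1[C@]1(COC(C)=O)CO1 | target

**Step count and risks**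

Total steps: 10. Longest linear sequence: 10 steps (1 to 22).

Steps most likely to fail:

Step 5 (Proposed new method). The carbonate offers no hydrogen-bond donor to the alkaloid, so facial discrimination may be poor. Electrophilic bromination of the arene or premature loss of the tert-butyl carbonate could also compete. The fallback leaves the route at allylic alcohol 7 and uses a Sharpless asymmetric epoxidation (Ti(OiPr)4, L-(+)-diethyl tartrate, tBuOOH, 4 Å molecular sieves, CH2Cl2, −20 °C). 2-Substituted allylic alcohols are established substrates for this reaction. The natural tartrate is expected to give the (S)-epoxy alcohol 14 directly, and the route is rejoined there at step 7. This detour also bypasses steps 4 and 6 and makes no compound outside the list (F0).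

Step 10. The phenoxide set free by fluoride may open the oxirane or cleave the acetate before it is acylated, and the angelate may isomerise to the tiglate under the basic fluoride conditions. The fallback separates unmasking from acylation. Compound 19 is desilylated with Bu4NF buffered by acetic acid (THF, −20 °C) to the neutral phenol {4-[(2R)-2-(acetoxymethyl)oxiran-2-yl]-3-hydroxyphenyl}methyl (2R)-2-methylbutanoate F1. F1 is then acylated with angelic anhydride 20 under Et3N and catalytic DMAP in CH2Cl2 at −20 °C, which returns to the route at target 22.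

Step 3. The hindered ortho-silyloxy boronate may undergo protodeboronation, or the aqueous base may remove the silyl group before coupling. The fallback reverses the polarity of the coupling under neutral conditions and sets out from aryl iodide 3. Propargyl alcohol is hydrostannylated at the internal carbon (Bu3SnH, Mo(CO)3(CNtBu)3, THF, 55 °C) to 2-(tributylstannyl)prop-2-en-1-ol F2. Stille coupling of F2 with 3 (Pd2(dba)3, AsPh3, CuI, DMF, 50 °C) rejoins the route at allylic alcohol 7 without passing through boronate 5.

**Further compounds**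

F0 | step 5 | none | none
F1 | step 10 | {4-[(2R)-2-(acetoxymethyl)oxiran-2-yl]-3-hydroxyphenyl}methyl (2R)-2-methylbutanoate | Oc1cc(COC(=O)[C@H](C)CC)ccc1[C@]1(COC(C)=O)CO1
F2 | step 3 | 2-(tributylstannyl)prop-2-en-1-ol | CCCC[Sn](CCCC)(CCCC)C(=C)CO
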